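Its constants stand for no real mixture; the rest is arithmetic.

The number to find for this flask is how many living ends 9.8 mM of initiator leaves, with 0.20 M of free monomer fed in over 25 min.

    free monomer + initiator → living end + monomer in chains (k1 = 55 /M/h)
    initiator → spent initiator (k2 = 0.62 /h)
    free monomer + living end → monomer in chains + living end, rate k3*[living end]*[free monomer] (k3 = 22 /M/h)

free monomer 0.20 M (fed, over 25 min); initiator 9.8 mM; time 6.0 h; the fed solution adds 0.20 times the starting volume

- average number of monomer units in a chain (chains begun, living or dead) at 6.0 h
- part of the free monomer that has reacted at 6.0 h

- charges are per starting volume, the dose included; the dosed solution carries all of it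
- the average divides the monomer in chains by the number of chains begun, living and dead together
- run time (flask): 6.0 h

No step ends a chain, so chains begun equal living ends, and dp is monomer in chains over c(living end). Once their number stands still, the living ends take a fixed share of the free monomer per hour. I call that share the pull: the growth constant times c(living end), a pseudo-first-order constant. After the feed the volume has grown, so the full charge stands at 0.167 M.

First I take growth alone, as if each initiator began a chain at once:

c(living end) = 8.17 mM; pull = 0.180 /h; c = 66.0 %; dp = 13.5

Then I add the decay of initiator. It races the start step, which at the full level of free monomer runs at 9.17 /h against 0.62 /h, so in this reckoning the start step wins 93.7 % of the initiator: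

c(living end) = 7.65 mM; c = 63.6 %; dp = 13.9

Last comes the feed. While it runs, I put free monomer at about half of its full level; the start step then still runs faster than the decay, but its share falls to 88.1 %. I count growth from the end of the feed and take off one free monomer per chain begun:

c(living end) = 7.19 mM; pull = 0.158 /h; free monomer left = 39.5 %; c = 60.5 %; dp = 14.0

If all the free monomer goes into these chains, my dp comes to 23.2.

The forecast gives dp 14.4 and c 60 %, with “the monomer decays roughly first order at about 0.15 per hour”. Its dp stands above mine, and its c below mine.

The simulation gives dp 14.4 and c 60.0 %, so the forecast holds. At 6.00 h this flask is not at rest: c(living end) reads 0.00696 M, and 40.0 % of the free monomer remains. That reading makes the pull 0.153 /h, which over the further 54.0 h leaves 0.0102 %; the flask then holds 0.0102 %. For the neighbour charged with 0.0059 M of initiator, my reckoning gives a pull of 0.0953 /h and 57.2 % of the free monomer left; that neighbour holds 58 % of its charge. At ten times the time, this flask reaches c >99.9 % and dp 23.9.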